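**Plan**
- Numbering: the target is a 1,4-diaryl-tetrahydro-1H,3H-furo[3,4-c]furan-3a-ol. Ring A is C1–O2–C3–C3a–C6a and ring B is C3a–C4–O5–C6–C6a. Both aryl groups are endo, trans to the cis ring-fusion OH (C3a) and H (C6a).
- C1 is a benzylic CH between ring oxygen O2 and the ring-fusion carbon C6a. It can therefore come from the CH2 end of an exocyclic C6a=C1 methylene on ring B: an arylpalladium adds there, palladium shifts one carbon to the benzylic position, and the CH2OH arm on C3a captures it. One operation cuts aryl–C1, C1–O2 and C6a–H.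
- The precursor is oxolane diol 8 (ring B complete). It is cut further at C6a=CH2 (ketone methylenation), C3–OH (ester reduction), C3a–OH (enol hydroxylation), C3a–C6a (Dieckmann) and O5–C6 (O–H insertion).
- Forward: aryl β-keto ester, asymmetric hydrogenation, O-alkylation, Dieckmann closure of ring B, hydroxylation, methylenation, reduction, then ring A closes in the key step.
- Stereochemistry: C4 from ligand-controlled hydrogenation; C3a from hydroxylation anti to the C4 aryl; C6a and C1 in the key step under substrate control (kinetic endo aryl).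

Key step: step 8

Assumption: the given SMILES is read as the endo,endo isomer (1S,3aR,4R,6aS), with both aryl groups trans to the cis ring-fusion OH and H; compounds 1, 3 and 9 are taken as commercial.

Oxolane numbering used for intermediates: C2 = target C4, C3 = C3a, C4 = C6a, C5 = C6.

Step 1
Reactants: 1 ethyl 3-(3,4-dimethoxyphenyl)-3-oxopropanoate
Product: 2 ethyl (3S)-3-(3,4-dimethoxyphenyl)-3-hydroxypropanoate
Conditions: H2 (50 bar), RuCl2[(R)-BINAP] (1 mol %), EtOH, 50 °C
Reagents that add atoms: none
Why: Noyori asymmetric hydrogenation of a β-keto ester through the ester-chelated ruthenium hydride should deliver hydride to one carbonyl face under ligand control and set the benzylic C–O stereocentre that becomes C4 of the target (the antipodal ligand is used if the sense proves opposite).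

Step 2
Reactants: 2 ethyl (3S)-3-(3,4-dimethoxyphenyl)-3-hydroxypropanoate; 3 ethyl diazoacetate
Product: 4 ethyl (3S)-3-(3,4-dimethoxyphenyl)-3-(2-ethoxy-2-oxoethoxy)propanoate
Conditions: Rh2(OAc)4 (1 mol %), CH2Cl2, 25 °C, slow addition of 3
Reagents that add atoms: ethyl diazoacetate (3), CCOC(=O)C=[N+]=[N-]
Why: Rhodium-carbene O–H insertion alkylates the secondary alcohol under neutral conditions, so the β-hydroxy ester can neither dehydrate nor undergo retro-aldol cleavage and the stereocentre is untouched.

Step 3
Reactants: 4 ethyl (3S)-3-(3,4-dimethoxyphenyl)-3-(2-ethoxy-2-oxoethoxy)propanoate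
Product: 5 ethyl (2S)-2-(3,4-dimethoxyphenyl)-4-oxooxolane-3-carboxylate (C3 epimers and enol)
Conditions: KOtBu (1.2 equiv), THF, −20 to 0 °C; AcOH quench
Reagents that add atoms: none
Why: Dieckmann condensation, in which the propanoate enolate acylates on the glycolate ester (5-exo-trig) and the product is held as its stabilised β-keto ester enolate, is the established regiochemistry for 3-oxa-adipates and closes ring B through the C3a–C6a bond; the low temperature is meant to keep the β-alkoxy enolate from eliminating so that C2 is not scrambled.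

Step 4
Reactants: 5 ethyl (2S)-2-(3,4-dimethoxyphenyl)-4-oxooxolane-3-carboxylate
Product: 6 ethyl (2R,3R)-2-(3,4-dimethoxyphenyl)-3-hydroxy-4-oxooxolane-3-carboxylate
Conditions: dimethyldioxirane (1.2 equiv), Ni(acac)2 (5 mol %), acetone/CH2Cl2, 0 °C
Reagents that add atoms: dimethyldioxirane, CC1(C)OO1
Why: Electrophilic α-hydroxylation of the β-keto ester enol should occur on the ring face opposite the adjacent C2 aryl group, placing OH trans and the ester cis to the aryl, which is the relationship between the ring-fusion OH and the neighbouring aryl in the target.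

Step 5
Reactants: 6 ethyl (2R,3R)-2-(3,4-dimethoxyphenyl)-3-hydroxy-4-oxooxolane-3-carboxylate
Product: 7 ethyl (2R,3S)-2-(3,4-dimethoxyphenyl)-3-hydroxy-4-methylideneoxolane-3-carboxylate
Conditions: Zn, CH2Br2, TiCl4 (pre-formed reagent), THF/CH2Cl2, 0 to 25 °C
Reagents that add atoms: dibromomethane, BrCBr
Why: Lombardo methylenation should convert the ketone chemoselectively beside the ester and the free tertiary alcohol, and because it is non-basic it avoids enolisation and retro-Claisen opening of the α-hydroxy-β-keto ester.

Step 6
Reactants: 7 ethyl (2R,3S)-2-(3,4-dimethoxyphenyl)-3-hydroxy-4-methylideneoxolane-3-carboxylate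
Product: 8 (2R,3R)-2-(3,4-dimethoxyphenyl)-3-(hydroxymethyl)-4-methylideneoxolan-3-ol
Conditions: LiAlH4, THF, 0 °C; Fieser work-up
Reagents that add atoms: none
Why: Hydride reduction of the ester gives the primary alcohol that becomes O2–C3 of ring A, while the stereocentres and the isolated alkene are not affected.

Step 7
Reactants: 9 3,4-dimethoxyaniline
Product: 10 3,4-dimethoxybenzenediazonium tetrafluoroborate
Conditions: NaNO2, aq. HBF4, 0 °C; precipitate washed with Et2O
Reagents that add atoms: sodium nitrite, [Na+].[O-]N=O; tetrafluoroboric acid, [H+].F[B-](F)(F)F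
Why: Standard diazotisation should give the bench-stable arenediazonium tetrafluoroborate that serves as the aryl donor.

Step 8
Reactants: 8 (2R,3R)-2-(3,4-dimethoxyphenyl)-3-(hydroxymethyl)-4-methylideneoxolan-3-ol; 10 3,4-dimethoxybenzenediazonium tetrafluoroborate
Product: 11 (1S,3aR,4R,6aS)-1,4-bis(3,4-dimethoxyphenyl)tetrahydro-1H,3H-furo[3,4-c]furan-3a(4H)-ol
Conditions: Pd2(dba)3 (3 mol %), 2,6-di-tert-butyl-4-methylpyridine (1.2 equiv), N,N-dimethylacetamide, 0 to 25 °C
Reagents that add atoms: 3,4-dimethoxybenzenediazonium tetrafluoroborate (10), COc1ccc([N+]#N)cc1OC.F[B-](F)(F)F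
Why: Proposed new method: oxidative addition of 10 to zerovalent palladium gives a cationic arylpalladium that adds across the exocyclic methylene (aryl to the CH2 terminus, forming the aryl–C1 bond; Pd to C6a on the face syn to the coordinating tertiary OH), β-hydride elimination of a benzylic hydrogen and syn re-insertion then move palladium one carbon to an η3-benzyl complex and leave H on C6a, and the pendant CH2OH displaces palladium at C1 with inversion (5-exo-tet) to close ring A and return zerovalent palladium. The closest known reactions are the Heck–Matsuda arylation, the palladium-catalysed 1,1-difunctionalisation of terminal alkenes with arenediazonium salts, and alcohol capture of η3-benzylpalladium in styrene hydroalkoxylation; new here are the 1,1-disubstituted alkene and the intramolecular O-capture. C6a is controlled because hydrogen arrives on the face that carried palladium, syn to the C3a–OH, and only this epimer has the benzylpalladium carbon cis to the CH2OH arm, so only the cis-fused bicycle can form. C1 is controlled by the preference of the palladium-bound styrene for the E geometry (aryl away from the quaternary C3a), the syn re-insertion and the anti C–O displacement, which together should place the aryl on the concave face, trans to H6a, as the kinetic endo isomer. The step needs β-hydride elimination toward the benzylic C–H and not toward the O–CH2 hydrogens at C6, which conjugation and the η3-benzyl sink should favour, and it needs the hindered non-coordinating base to trap HBF4 so that neither benzylic ether epimerises.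

**Compound list**
1 | ethyl 3-(3,4-dimethoxyphenyl)-3-oxopropanoate | CCOC(=O)CC(=O)c1ccc(OC)c(OC)c1 | starting material
2 | ethyl (3S)-3-(3,4-dimethoxyphenyl)-3-hydroxypropanoate | CCOC(=O)C[C@H](O)c1ccc(OC)c(OC)c1 | intermediate
3 | ethyl diazoacetate | CCOC(=O)C=[N+]=[N-] | starting material
4 | ethyl (3S)-3-(3,4-dimethoxyphenyl)-3-(2-ethoxy-2-oxoethoxy)propanoate | CCOC(=O)C[C@H](OCC(=O)OCC)c1ccc(OC)c(OC)c1 | intermediate
5 | ethyl (2S)-2-(3,4-dimethoxyphenyl)-4-oxooxolane-3-carboxylate (C3 epimers and enol) | CCOC(=O)C1C(=O)CO[C@@H]1c1ccc(OC)c(OC)c1 | intermediate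
6 | ethyl (2R,3R)-2-(3,4-dimethoxyphenyl)-3-hydroxy-4-oxooxolane-3-carboxylate (OH trans to aryl; the C2 descriptor changes by CIP priority only) | CCOC(=O)[C@]1(O)C(=O)CO[C@@H]1c1ccc(OC)c(OC)c1 | intermediate
7 | ethyl (2R,3S)-2-(3,4-dimethoxyphenyl)-3-hydroxy-4-methylideneoxolane-3-carboxylate | CCOC(=O)[C@]1(O)C(=C)CO[C@@H]1c1ccc(OC)c(OC)c1 | intermediate
8 | (2R,3R)-2-(3,4-dimethoxyphenyl)-3-(hydroxymethyl)-4-methylideneoxolan-3-ol (CH2OH cis to aryl) | OC[C@@]1(O)[C@@H](c2ccc(OC)c(OC)c2)OCC1=C | intermediate
9 | 3,4-dimethoxyaniline | COc1ccc(N)cc1OC | starting material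
10 | 3,4-dimethoxybenzenediazonium tetrafluoroborate | COc1ccc([N+]#N)cc1OC.F[B-](F)(F)F | intermediate
11 | (1S,3aR,4R,6aS)-1,4-bis(3,4-dimethoxyphenyl)tetrahydro-1H,3H-furo[3,4-c]furan-3a(4H)-ol | COc1ccc([C@H]2OC[C@@]3(O)[C@@H](c4ccc(OC)c(OC)c4)OC[C@@H]23)cc1OC | target

Total step count: 8. Longest linear sequence: 7 (steps 1 to 6 and 8; step 7 is a one-step side branch).

**Steps most likely to fail**

Step 8 (Proposed new method). After aryl transfer the palladium may walk toward the ring oxygen by β-hydride elimination from C6–H and be lost as an enol ether or acetal, or it may leave as a plain Heck styrene before C–O capture. The fallback uses known chemistry, sets out from 8 and returns at 11. Hydroboration of the methylene with 9-BBN from the face opposite the aryl and CH2OH groups, then NaOH/H2O2, should give the triol (2R,3R,4R)-2-(3,4-dimethoxyphenyl)-3,4-bis(hydroxymethyl)oxolan-3-ol F1. Fétizon oxidation (Ag2CO3 on Celite, toluene, reflux) should oxidise the less hindered primary alcohol and close the hydroxy lactone (3aR,4R,6aR)-4-(3,4-dimethoxyphenyl)-3a-hydroxytetrahydro-1H,3H-furo[3,4-c]furan-1-one F2. (3,4-Dimethoxyphenyl)lithium F3, made from 4-bromo-1,2-dimethoxybenzene and n-BuLi and used in excess in THF at −78 °C, should add to the lactone carbonyl to give the lactol 1,4-bis(3,4-dimethoxyphenyl)tetrahydro-1H,3H-furo[3,4-c]furan-1,3a-diol F4 (C1 epimers). Et3SiH/BF3·OEt2 in CH2Cl2 at −78 °C should then reduce the aryl-substituted oxocarbenium ion from the convex face, leaving the aryl endo, to give 11. In this variant the aryl–C1 bond is made by carbonyl addition and C1 is set by hydride delivery, not by the palladium shift.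

Step 3. The β-alkoxy ester enolate may expel the glycolate alkoxide and re-add it, which erodes the configuration at C2, or the glycolate enolate may cyclise in the other direction. The fallback sets out from 2 and returns at 5 and reverses the order of bond formation. The dianion of 2 (LDA, 2.2 equiv, THF, −50 °C; Fráter–Seebach-type, unable to eliminate) is C-acylated with 2-chloro-N-methoxy-N-methylacetamide to give ethyl (3S)-2-(chloroacetyl)-3-(3,4-dimethoxyphenyl)-3-hydroxypropanoate F5. K2CO3 in MeCN then closes ring B by intramolecular O-alkylation (5-exo-tet Williamson reaction) to give 5.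

Step 5. The Lewis-acidic titanium reagent may trigger an α-ketol shift or ring opening of the α-hydroxy-β-keto ester, or methylene transfer to the hindered ketone may stall. The fallback sets out from 6 and returns at 7 by addition then elimination. Me3SiCH2MgCl with CeCl3 (THF, −78 °C) should add to the ketone only, giving ethyl (2R,3R)-2-(3,4-dimethoxyphenyl)-3,4-dihydroxy-4-[(trimethylsilyl)methyl]oxolane-3-carboxylate F6 (C4 epimers). KH in THF at 0 °C should then effect Peterson elimination to 7.

**Further compounds**
F1 | step 8 | (2R,3R,4R)-2-(3,4-dimethoxyphenyl)-3,4-bis(hydroxymethyl)oxolan-3-ol | OC[C@@]1(O)[C@@H](c2ccc(OC)c(OC)c2)OC[C@H]1CO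
F2 | step 8 | (3aR,4R,6aR)-4-(3,4-dimethoxyphenyl)-3a-hydroxytetrahydro-1H,3H-furo[3,4-c]furan-1-one | O=C1OC[C@@]2(O)[C@@H](c3ccc(OC)c(OC)c3)OC[C@@H]12
F3 | step 8 | (3,4-dimethoxyphenyl)lithium | [Li]c1ccc(OC)c(OC)c1
F4 | step 8 | 1,4-bis(3,4-dimethoxyphenyl)tetrahydro-1H,3H-furo[3,4-c]furan-1,3a-diol (C1 epimers) | COc1ccc(C2(O)OC[C@@]3(O)[C@@H](c4ccc(OC)c(OC)c4)OC[C@@H]23)cc1OC
F5 | step 3 | ethyl (3S)-2-(chloroacetyl)-3-(3,4-dimethoxyphenyl)-3-hydroxypropanoate | CCOC(=O)C(C(=O)CCl)[C@H](O)c1ccc(OC)c(OC)c1
F6 | step 5 | ethyl (2R,3R)-2-(3,4-dimethoxyphenyl)-3,4-dihydroxy-4-[(trimethylsilyl)methyl]oxolane-3-carboxylate (C4 epimers) | CCOC(=O)[C@]1(O)C(O)(C[Si](C)(C)C)CO[C@@H]1c1ccc(OC)c(OC)c1
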